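**Assumption:** Atom labels of the target are used for all intermediates (isochromene O2, C1, C3–C8a; side chain C9=C10–C11; oxolane C2'–C5'). 2-C-Methyl-D-ribono-1,4-lactone and (S)-5-(hydroxymethyl)furan-2(5H)-one are taken as the purchased chiral compounds.

## Retrosynthetic overview

1. The pyran ring is closed last, by 6-endo addition of C1–OH to C3 of an ynenone; the C4a–C4 bond before it comes from Sonogashira coupling of core 16 with enyne 10.
2. Ring A is closed at C4a–C8a by a photoredox radical addition–elimination onto a trichlorovinyl ketone (C5, C4a and Cl come from trichloroethylene).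
3. C7 and C8 are bought in 2-C-methyl-D-ribonolactone; an orthoformate cage tying O7, O8 and O(C1) lets ring A close only in the all-cis sense, which fixes C8a.
4. The side chain comes from (S)-5-(hydroxymethyl)furanone: trans cuprate addition sets C3', chelation-controlled diynyl addition sets C11, directed reduction gives the E-alkene.
5. Ring order: oxolane (bought) → orthoformate cage → ring A → pyran.

## Route

**Step 1**
Reactants: 1 (S)-5-(hydroxymethyl)furan-2(5H)-one
Product: 2 (S)-5-[(trityloxy)methyl]furan-2(5H)-one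
Conditions: TrCl, pyridine, DMAP (cat.), CH2Cl2, rt
Reagents that add atoms: trityl chloride, ClC(c1ccccc1)(c1ccccc1)c1ccccc1
Why: Tritylation (ether protection) of the primary alcohol; the bulky group shields one face of the butenolide for step 2.

**Step 2**
Reactants: 2 (S)-5-[(trityloxy)methyl]furan-2(5H)-one
Product: 3 (4S,5S)-4-methyl-5-[(trityloxy)methyl]oxolan-2-one
Conditions: MeLi, CuI, Et2O, −78 °C (Me2CuLi); then 2, −78 → −40 °C; aq. NH4Cl
Reagents that add atoms: methyllithium, [Li]C
Why: Gilman cuprate conjugate addition to the butenolide occurs anti to the CH2OTr group, so C3' is set trans to the bought C2' centre.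

**Step 3**
Reactants: 3 (4S,5S)-4-methyl-5-[(trityloxy)methyl]oxolan-2-one
Product: 5 [(2S,3S)-3-methyloxolan-2-yl]methanol, via lactol 4 (not isolated)
Conditions: iBu2AlH, CH2Cl2, −78 °C; then Et3SiH, BF3·OEt2, CH2Cl2, −78 → 0 °C
Reagents that add atoms: none
Why: Lactone-to-ether reduction (partial reduction to the lactol, then ionic hydrogenation of the oxocarbenium ion) with concurrent reductive detritylation; no stereocentre is touched.

**Step 4**
Reactants: 5 [(2S,3S)-3-methyloxolan-2-yl]methanol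
Product: 6 (2S,3S)-3-methyloxolane-2-carboxylic acid
Conditions: TEMPO (cat.), NaOCl (cat.), NaClO2, MeCN/phosphate buffer pH 6.7, 35 °C
Reagents that add atoms: sodium chlorite, [Na+].[O-]Cl=O
Why: TEMPO/chlorite oxidation of the primary alcohol to the acid under buffered conditions that do not epimerize C2'.

**Step 5**
Reactants: 6 (2S,3S)-3-methyloxolane-2-carboxylic acid
Product: 7 1-[(2S,3S)-3-methyloxolan-2-yl]ethan-1-one
Conditions: MeLi (2.2 equiv), Et2O, 0 °C; inverse quench into 1 M HCl
Reagents that add atoms: methyllithium, [Li]C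
Why: Ketone synthesis from a carboxylic acid: MeLi adds to the lithium carboxylate to give a stable gem-dialkoxide that collapses to the methyl ketone on quench.

**Step 6**
Reactants: 7 1-[(2S,3S)-3-methyloxolan-2-yl]ethan-1-one
Product: 8 (2S)-2-[(2S,3S)-3-methyloxolan-2-yl]-6-(trimethylsilyl)hexa-3,5-diyn-2-ol
Conditions: Me3SiC≡CC≡CSiMe3, MeLi·LiBr, THF, rt; MgBr2·OEt2, −78 °C; then 7, Et2O/CH2Cl2, −78 → −20 °C; aq. NH4Cl
Reagents that add atoms: 1,4-bis(trimethylsilyl)buta-1,3-diyne, C[Si](C)(C)C#CC#C[Si](C)(C)C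
Why: Cram-chelate-controlled 1,2-addition: magnesium bridges the ketone and oxolane oxygens and the diynyl nucleophile attacks from the C2'–H face (anti to C3'), which gives the (S)-carbinol C11.

**Step 7**
Reactants: 8 (2S)-2-[(2S,3S)-3-methyloxolan-2-yl]-6-(trimethylsilyl)hexa-3,5-diyn-2-ol
Product: 10 (2S,3E)-2-[(2S,3S)-3-methyloxolan-2-yl]hex-3-en-5-yn-2-ol, via silyl enyne 9 (not isolated)
Conditions: NaAlH2(OCH2CH2OMe)2, THF, 0 °C → rt; then K2CO3, MeOH, rt
Reagents that add atoms: none
Why: Alkoxide-directed trans-hydroalumination (propargylic alcohol reduction) converts only the alkyne next to the carbinol into the E-alkene, and base methanolysis removes the alkynyl silane.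

**Step 8**
Reactants: 11 2-C-methyl-D-ribono-1,4-lactone
Product: 12 2,3-O-(methoxymethylidene)-2-C-methyl-D-ribono-1,4-lactone
Conditions: HC(OMe)3 (1.2 equiv), CSA (cat.), THF, rt; Et3N
Reagents that add atoms: trimethyl orthoformate, COC(OC)OC
Why: Acid-catalysed orthoester exchange on the cis-2,3-diol gives the cyclic orthoformate (epimer mixture at the new acetal carbon, lost later) and leaves the primary OH free.

**Step 9**
Reactants: 12 2,3-O-(methoxymethylidene)-2-C-methyl-D-ribono-1,4-lactone
Product: 14 2,3,3-trichloro-1-[(1R,4R,5R,6R)-4-hydroxy-6-methyl-2,7,8-trioxabicyclo[3.2.1]octan-6-yl]prop-2-en-1-one, via hemiketal 13 (not isolated)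
Conditions: Cl2C=CHCl, n-BuLi (2.5 equiv), THF/Et2O, −78 °C; then 12, −78 °C; aq. NaHCO3; then CSA (cat.), 4 Å MS, CH2Cl2, rt; Et3N
Reagents that add atoms: trichloroethylene, ClC=C(Cl)Cl
Why: Organolithium mono-addition to the lactone gives the hemiketal; acid-catalysed intramolecular orthoester exchange by the primary OH of its open-chain tautomer then forms the orthoformate cage (O7, O8, O–C1), which holds the ketone open and leaves only the C8a–OH free, its single possible configuration at the cage carbon being dictated by C7 and C8.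

**Step 10**
Reactants: 14 the cage hydroxy ketone
Product: 15 2-oxo-2-{[(1R,4R,5R,6R)-6-methyl-6-(2,3,3-trichloroprop-2-enoyl)-2,7,8-trioxabicyclo[3.2.1]octan-4-yl]oxy}acetic acid
Conditions: (COCl)2 (2 equiv), 2,6-lutidine, Et2O, 0 °C; then H2O
Reagents that add atoms: oxalyl chloride, O=C(Cl)C(Cl)=O; water, O
Why: O-Acylation with oxalyl chloride and hydrolysis of the second acyl chloride gives the alkyl hydrogen oxalate radical precursor, without a nucleophilic base that could attack the trichlorovinyl ketone.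

**Step 11**
Reactants: 15 the hydrogen oxalate
Product: 16 5,6,1'-O-orthoformate (O7, O8, O–C1 cage) of (4S,5R,6R)-2,3-dichloro-5,6-dihydroxy-4-(hydroxymethyl)-6-methylcyclohex-2-en-1-one
Conditions: [Ir(dF(CF3)ppy)2(dtbbpy)]PF6 (2 mol %), Cs2CO3 (1.5 equiv), DME/DMF 3:1 (0.01 M), H2O (10 equiv), 450 nm LEDs, 60 °C
Reagents that add atoms: none
Why: Proposed new method: redox-neutral photoredox deoxygenative radical alkenylation–annulation, in which excited trivalent iridium oxidizes the cesium oxalate, loss of two CO2 gives the C8a radical, this adds 6-endo-trig to the CCl2 carbon (the enone β-carbon, favoured over 5-exo attack at the α-carbon by polarity), and divalent iridium reduces the α-keto radical to an enolate that expels chloride to give the 2,3-dichloroenone; in the rigid cage the chain on C7 can reach C8a only through the position gauche to C7 (the one anti to C7 cannot close a six-membered ring), so C4a replaces the former C–O with inversion and C8a–H ends anti, CH2O syn, to O7/O8; the closest known reactions are photoredox oxalate-based deoxygenative Giese additions and radical addition–elimination (trichlorovinylation) on polychloroalkenes.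

**Step 12**
Reactants: 16 the caged 2,3-dichloroenone; 10 (2S,3E)-2-[(2S,3S)-3-methyloxolan-2-yl]hex-3-en-5-yn-2-ol
Product: 17 orthoformate-caged (4S,5R,6R)-2-chloro-5,6-dihydroxy-4-(hydroxymethyl)-3-{(3E,5S)-5-hydroxy-5-[(2S,3S)-3-methyloxolan-2-yl]hex-3-en-1-yn-1-yl}-6-methylcyclohex-2-en-1-one
Conditions: Pd(PPh3)2Cl2 (5 mol %), CuI (10 mol %), iPr2NEt, THF, rt
Reagents that add atoms: none
Why: Sonogashira coupling: zerovalent palladium inserts only into the β-chloride (a vinylogous acid chloride), so the C5 chloride, the cage and all stereocentres are untouched.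

**Step 13**
Reactants: 17 the caged enyne-enone
Product: 19 (7R,8R,8aS)-5-chloro-7,8-dihydroxy-3-{(1E,3S)-3-hydroxy-3-[(2S,3S)-3-methyloxolan-2-yl]but-1-en-1-yl}-7-methyl-1,7,8,8a-tetrahydro-6H-isochromen-6-one, via triol 18 (not isolated)
Conditions: PPTS (cat.), MeOH, 40 °C; then K2CO3 (0.3 equiv), MeOH, 0 °C
Reagents that add atoms: none
Why: Acid-catalysed orthoester exchange with methanol frees O7–H, O8–H and C1–OH, and the primary alkoxide closes the pyran by 6-endo-dig 1,6-oxa-Michael addition at C3 (attack at C4 is electronically disfavoured and O8 would need a bridgehead alkene); protonation at C4 gives the dienone with C8a unchanged.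

## Compound list

1 | (S)-5-(hydroxymethyl)furan-2(5H)-one | C1=CC(=O)O[C@@H]1CO | starting material
2 | (S)-5-[(trityloxy)methyl]furan-2(5H)-one | C1=CC(=O)O[C@@H]1COC(c2ccccc2)(c2ccccc2)c2ccccc2 | intermediate
3 | (4S,5S)-4-methyl-5-[(trityloxy)methyl]oxolan-2-one | C[C@H]1CC(=O)O[C@@H]1COC(c2ccccc2)(c2ccccc2)c2ccccc2 | intermediate
4 | (4S,5S)-4-methyl-5-[(trityloxy)methyl]oxolan-2-ol (lactol, anomer mixture) | C[C@H]1CC(O)O[C@@H]1COC(c2ccccc2)(c2ccccc2)c2ccccc2 | intermediate
5 | [(2S,3S)-3-methyloxolan-2-yl]methanol | C[C@H]1CCO[C@@H]1CO | intermediate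
6 | (2S,3S)-3-methyloxolane-2-carboxylic acid | C[C@H]1CCO[C@@H]1C(O)=O | intermediate
7 | 1-[(2S,3S)-3-methyloxolan-2-yl]ethan-1-one | C[C@H]1CCO[C@@H]1C(C)=O | intermediate
8 | (2S)-2-[(2S,3S)-3-methyloxolan-2-yl]-6-(trimethylsilyl)hexa-3,5-diyn-2-ol | C[C@H]1CCO[C@@H]1[C@@](C)(O)C#CC#C[Si](C)(C)C | intermediate
9 | (2S,3E)-2-[(2S,3S)-3-methyloxolan-2-yl]-6-(trimethylsilyl)hex-3-en-5-yn-2-ol | C[C@H]1CCO[C@@H]1[C@@](C)(O)/C=C/C#C[Si](C)(C)C | intermediate
10 | (2S,3E)-2-[(2S,3S)-3-methyloxolan-2-yl]hex-3-en-5-yn-2-ol | C[C@H]1CCO[C@@H]1[C@@](C)(O)/C=C/C#C | intermediate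
11 | 2-C-methyl-D-ribono-1,4-lactone, (3R,4R,5R)-3,4-dihydroxy-5-(hydroxymethyl)-3-methyloxolan-2-one | O=C1[C@](C)(O)[C@H](O)[C@@H](CO)O1 | starting material
12 | 2,3-O-(methoxymethylidene)-2-C-methyl-D-ribono-1,4-lactone (acetal epimers) | O=C1[C@]2(C)OC(OC)O[C@@H]2[C@@H](CO)O1 | intermediate
13 | 2,3-O-(methoxymethylidene)-2-C-methyl-1-C-(trichlorovinyl)-D-ribofuranose (hemiketal, anomer mixture) | OC1(C(Cl)=C(Cl)Cl)[C@]2(C)OC(OC)O[C@@H]2[C@@H](CO)O1 | intermediate
14 | 2,3,3-trichloro-1-[(1R,4R,5R,6R)-4-hydroxy-6-methyl-2,7,8-trioxabicyclo[3.2.1]octan-6-yl]prop-2-en-1-one | O=C(C(Cl)=C(Cl)Cl)[C@]1(C)O[C@@H]2OC[C@@H](O)[C@H]1O2 | intermediate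
15 | 2-oxo-2-{[(1R,4R,5R,6R)-6-methyl-6-(2,3,3-trichloroprop-2-enoyl)-2,7,8-trioxabicyclo[3.2.1]octan-4-yl]oxy}acetic acid | O=C(C(Cl)=C(Cl)Cl)[C@]1(C)O[C@@H]2OC[C@@H](OC(=O)C(O)=O)[C@H]1O2 | intermediate
16 | orthoformate cage (O7, O8, O–C1 joined by one CH) of (4S,5R,6R)-2,3-dichloro-5,6-dihydroxy-4-(hydroxymethyl)-6-methylcyclohex-2-en-1-one | ClC1=C(Cl)C(=O)[C@]2(C)O[C@@H]3OC[C@H]1[C@H]2O3 | intermediate
17 | orthoformate cage of (4S,5R,6R)-2-chloro-5,6-dihydroxy-4-(hydroxymethyl)-3-{(3E,5S)-5-hydroxy-5-[(2S,3S)-3-methyloxolan-2-yl]hex-3-en-1-yn-1-yl}-6-methylcyclohex-2-en-1-one | C[C@H]1CCO[C@@H]1[C@@](C)(O)/C=C/C#CC1=C(Cl)C(=O)[C@]2(C)O[C@@H]3OC[C@H]1[C@H]2O3 | intermediate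
18 | (4S,5R,6R)-2-chloro-5,6-dihydroxy-4-(hydroxymethyl)-3-{(3E,5S)-5-hydroxy-5-[(2S,3S)-3-methyloxolan-2-yl]hex-3-en-1-yn-1-yl}-6-methylcyclohex-2-en-1-one | C[C@H]1CCO[C@@H]1[C@@](C)(O)/C=C/C#CC1=C(Cl)C(=O)[C@](C)(O)[C@H](O)[C@@H]1CO | intermediate
19 | (7R,8R,8aS)-5-chloro-7,8-dihydroxy-3-{(1E,3S)-3-hydroxy-3-[(2S,3S)-3-methyloxolan-2-yl]but-1-en-1-yl}-7-methyl-1,7,8,8a-tetrahydro-6H-isochromen-6-one (CNP0432723.3) | C[C@H]1CCO[C@@H]1[C@@](C)(O)/C=C/C1=CC2=C(Cl)C(=O)[C@](C)(O)[C@H](O)[C@@H]2CO1 | target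

## Step count and risks

Total steps: 13. Longest linear sequence: 9 (steps 1–7, then 12 and 13).

**Step 11 (proposed new method).** Risks are slow decarboxylation of the secondary alkoxycarbonyl radical, direct reduction of the trichlorovinyl ketone by the photocatalyst, and 5-exo attack. The fallback uses known chemistry and sets out from 14. The alcohol is converted with PhOC(S)Cl/pyridine (CH2Cl2, 0 °C) into the O-phenyl thionocarbonate F1. F1 is then run in a classical thermal tin-hydride radical chain (Bu3SnH by syringe pump, AIBN, benzene, 80 °C, 0.005 M): Barton–McCombie C–O homolysis gives the same cage-bound C8a radical, which cyclizes onto the trichlorovinyl group and loses a chlorine atom. The fallback comes back to the route at 16.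

**Step 9.** The lactone may add the carbenoid poorly, or the hemiketal may not open to the cage. The fallback sets out from 12 and goes through an acyclic amide instead of the hemiketal. Aminolysis with Me(MeO)NH·HCl/iPrMgCl (THF, −20 °C) gives the open-chain Weinreb amide diol F2. PPTS (CH2Cl2, 4 Å MS) closes it to the caged Weinreb amide F3. Trichlorovinyllithium (2.2 equiv, −78 °C) then gives the ketone, and the fallback comes back at 14.

**Step 13.** Risks are acid sensitivity of the tertiary allylic alcohol, 5-exo closure, and base epimerization at C8a. The fallback sets out from 17 and separates the two events. The cage is cleaved with PPTS/MeOH and the triol 18 is isolated. The pyran is then closed under neutral conditions by carbophilic alkyne activation (Ph3PAuCl/AgOTf, 5 mol %, CH2Cl2, rt; 6-endo-dig hydroalkoxylation) instead of alkoxide conjugate addition. The fallback comes back at 19. Compounds beyond the list: none F0.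

## Further compounds

F1 | step 11 | O-[(1R,4R,5R,6R)-6-methyl-6-(2,3,3-trichloroprop-2-enoyl)-2,7,8-trioxabicyclo[3.2.1]octan-4-yl] O-phenyl carbonothioate | O=C(C(Cl)=C(Cl)Cl)[C@]1(C)O[C@@H]2OC[C@@H](OC(=S)Oc3ccccc3)[C@H]1O2
F2 | step 9 | N-methoxy-N-methyl-2,3-O-(methoxymethylidene)-2-C-methyl-D-ribonamide (acetal epimers) | CON(C)C(=O)[C@]1(C)OC(OC)O[C@@H]1[C@H](O)CO
F3 | step 9 | (1R,4R,5R,6R)-4-hydroxy-N-methoxy-N,6-dimethyl-2,7,8-trioxabicyclo[3.2.1]octane-6-carboxamide | CON(C)C(=O)[C@]1(C)O[C@@H]2OC[C@@H](O)[C@H]1O2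
F0 | step 13 | none | none
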